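**Retrosynthetic overview**

- Feature used (terpenoid numbering): ring C (C8, C9, C11, C12, C13, C14) is the only bridge between the AB drimane decalin and the DE cyclohepta[b]furan. Its two bonds to ring D, C8–C14 and C12–C13, end on the adjacent carbons C14 and C13, the β- and α-carbons of a C24 ketone.
- Both bonds are cut at once: a retro Giese–aldol (iron-hydride MHAT radical–polar crossover annulation) leads to γ-bicyclohomofarnesal (C8 exocyclic alkene, C12 aldehyde) and a 4-silyloxy-4,5-dihydrocyclohepta[b]furan-8-one (C13=C14 enone).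
- The alkylidene butenolide ring E is carried as a furan and unmasked last (singlet oxygen, then dehydration toward C24). The C12 hydroxyl and the C24 ketone left by the annulation are removed before that.
- The AB aldehyde comes from (+)-sclareolide (C5, C9, C10 bought). The DE enone comes from furan-3-carbaldehyde by asymmetric allylboration (C16), C2 acylation through acrolein, and ring-closing metathesis.
- Ring order: A and B bought, E bought as a furan, D by metathesis, C last by the annulation, E finally oxidised.

Key step: step 11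

Remark on the chemistry:
- Numbering: C8 = methyl-bearing quaternary carbon at the B/C fusion; C9 and C11 = ring-C atoms on the AB side; C12 = ring-C CH2 next to C13; C13 and C14 = C/D fusion carbons; C15 = ring-D CH2; C16 = oxygenated carbon; C24 = ring-D carbon between C13 and the furan; C25 = furan carbon bonded to C24.
- Assumption: the (R)-configured phosphoric acid is taken to be the antipode that gives the R carbinol in step 6. If the sense proves opposite, its enantiomer is used.

**Route**

Step 1
Reactants: 1 (+)-sclareolide
Product: 2 (1R,2R,4aS,8aS)-1-(2-hydroxyethyl)-2,5,5,8a-tetramethyldecahydronaphthalen-2-ol (8α,12-diol)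
Conditions: LiAlH4, THF, 0 °C to rt; aqueous work-up
Reagents that add atoms: none
Why: Hydride reduction of the γ-lactone should open it to the primary C12 alcohol and the tertiary 8α-alcohol without touching C5, C8, C9 or C10.

Step 2
Reactants: 2 8α,12-diol
Product: 3 2-[(1R,2R,4aS,8aS)-2-hydroxy-2,5,5,8a-tetramethyldecahydronaphthalen-1-yl]ethyl acetate
Conditions: Ac2O, pyridine, CH2Cl2, 0 °C to rt
Reagents that add atoms: acetic anhydride, CC(=O)OC(C)=O
Why: Selective O-acylation should occur because only the primary hydroxyl reacts under these conditions, while the hindered tertiary C8 hydroxyl stays free for the dehydration.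

Step 3
Reactants: 3 hydroxy acetate
Product: 5 2-[(1S,4aS,8aS)-5,5,8a-trimethyl-2-methylenedecahydronaphthalen-1-yl]ethyl acetate, via C8 chlorosulfite 4 (not isolated)
Conditions: SOCl2, pyridine, CH2Cl2, −78 °C; chromatography on AgNO3-impregnated silica
Reagents that add atoms: none
Why: E2 dehydration through the chlorosulfite should favour the exocyclic C8 alkene, because the equatorial 8α leaving group has only methyl hydrogens anti-periplanar; a minor C7–C8 isomer is harmless (it gives the same C8 radical in step 11) and the tetrasubstituted C8–C9 isomer is removed on the silver-doped silica.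

Step 4
Reactants: 5 alkenyl acetate
Product: 6 γ-bicyclohomofarnesol, 2-[(1S,4aS,8aS)-5,5,8a-trimethyl-2-methylenedecahydronaphthalen-1-yl]ethanol
Conditions: K2CO3 (cat.), MeOH, rt
Reagents that add atoms: none
Why: Base-catalysed methanolysis of the acetate should free the primary alcohol without moving the alkene.

Step 5
Reactants: 6 γ-bicyclohomofarnesol
Product: 7 γ-bicyclohomofarnesal, 2-[(1S,4aS,8aS)-5,5,8a-trimethyl-2-methylenedecahydronaphthalen-1-yl]acetaldehyde
Conditions: n-Pr4N[RuO4] (5 mol%), NMO, 4 Å MS, CH2Cl2, rt
Reagents that add atoms: none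
Why: The Ley–Griffith oxidation is neutral, so the γ,δ-unsaturated aldehyde should form without alkene migration or carbonyl-ene closure, and C9 (β to the aldehyde) cannot epimerise.

Step 6
Reactants: 8 furan-3-carbaldehyde; 9 allylboronic acid pinacol ester
Product: 11 (R)-1-(furan-3-yl)but-3-en-1-ol, via pinacol borate ester 10 (not isolated)
Conditions: (R)-TRIP phosphoric acid (5 mol%), toluene, −30 °C; aqueous work-up
Reagents that add atoms: none
Why: In this chiral Brønsted acid-catalysed allylboration the acid hydrogen-bonds to a boronate oxygen in a closed chair transition state and its 3,3'-aryl groups should leave the Re face of the aldehyde open, which sets C16 as R.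

Step 7
Reactants: 11 (R)-1-(furan-3-yl)but-3-en-1-ol; 12 acrolein
Product: 14 (1R)-1-[2-(1-hydroxyprop-2-en-1-yl)furan-3-yl]but-3-en-1-ol (epimers at the new carbinol), via dilithio alkoxide 13 (not isolated)
Conditions: n-BuLi (2.2 equiv), THF, −78 to 0 °C; acrolein, −78 °C; H2O
Reagents that add atoms: none
Why: Alkoxide-directed lithiation should take place at the adjacent furan C2–H, which is also an acidic α-position, and the aryllithium should add 1,2 to acrolein at low temperature; the new carbinol centre is destroyed in step 8.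

Step 8
Reactants: 14 diol
Product: 15 1-{3-[(1R)-1-hydroxybut-3-en-1-yl]furan-2-yl}prop-2-en-1-one
Conditions: activated MnO2, CH2Cl2, 0 °C to rt, monitored
Reagents that add atoms: none
Why: MnO2 oxidation should be chemoselective, since the doubly activated (allylic and 2-furyl) carbinol reacts much faster than the singly activated 3-furyl carbinol at C16.

Step 9
Reactants: 15 hydroxy enone
Product: 16 1-{3-[(1R)-1-(tert-butyldimethylsilyloxy)but-3-en-1-yl]furan-2-yl}prop-2-en-1-one
Conditions: TBSOTf, 2,6-lutidine, CH2Cl2, −78 °C
Reagents that add atoms: tert-butyldimethylsilyl triflate, CC(C)(C)[Si](C)(C)OS(=O)(=O)C(F)(F)F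
Why: Silylation with the triflate and a hindered, non-nucleophilic base should protect the C16 alcohol without aza-Michael addition to the vinyl ketone, which has no enolisable position.

Step 10
Reactants: 16 silyloxy dienone
Product: 17 (4R)-4-(tert-butyldimethylsilyloxy)-4,5-dihydro-8H-cyclohepta[b]furan-8-one
Conditions: (H2IMes)(PCy3)Cl2Ru=CHPh (second-generation Grubbs catalyst, 5 mol%), CH2Cl2 (2 mM), 40 °C
Reagents that add atoms: none
Why: Ring-closing metathesis should start at the terminal alkene and close onto the vinyl ketone, giving the seven-membered cis-enone (ring D) fused to the furan with loss of ethylene.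

Step 11
Reactants: 7 γ-bicyclohomofarnesal; 17 furan-fused cycloheptenone
Product: 19 pentacyclic C12-hydroxy C24-ketone with C16 silyl ether, via iron enolate 18 (not isolated)
Conditions: Fe(acac)3 (50 mol%), PhSiH3 (2.5 equiv), EtOH (5 equiv), ClCH2CH2Cl, 0 °C to rt, argon; 7 in 1.5-fold excess
Reagents that add atoms: none
Why: A trivalent iron hydride formed from Fe(acac)3 and PhSiH3 should transfer a hydrogen atom to the C8 exocyclic methylene of 7 (the only electron-neutral alkene present), the nucleophilic tertiary C8 radical adds in Giese fashion to the β-carbon C14 of enone 17, and the C13 α-keto radical is reduced by divalent iron to enolate 18, which attacks the C12 aldehyde. The closest known reaction type is the iron-hydride MHAT-initiated Giese–aldol radical–polar crossover annulation of γ,δ-unsaturated aldehydes with cyclic enones. Ring C is closed by a 6-(enolexo)-exo-trig aldol through a chair with the C8–C14 and C9–C11 bonds equatorial, and no other ring size can form because the aldehyde carbon lies four atoms from C8. C8 is set by bond formation on the face away from the axial C10 methyl, which leaves the new C8 methyl axial; C14 is set by approach to the enone face opposite the pseudoaxial C16 silyloxy group, so that C8 and the C16 oxygen end up trans on ring D. C13 and the C12 carbinol arise under aldol control but are not relied on, since C12 is removed in step 12 and C13 is equilibrated in step 13. The step needs facial selectivity on both partners and donor/acceptor cross-selectivity, which are secured by the 1,3-diaxial methyl of the decalin, the bulky silyl ether two atoms from C14, and the polarity match between a tertiary alkyl radical and an unhindered enone β-CH.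

Step 12
Reactants: 19 pentacyclic aldol
Product: 21 pentacyclic C12–C13 enone, via C12 mesylate 20 (not isolated)
Conditions: MsCl, Et3N, CH2Cl2, 0 °C to rt
Reagents that add atoms: none
Why: Mesylation followed by E1cB elimination through the C13 enolate should give the furyl enone from either C12 or C13 epimer; C14 is untouched because its hydrogen is not conjugated to the carbonyl.

Step 13
Reactants: 21 pentacyclic enone
Product: 23 pentacyclic C24 furyl ketone (trans C/D), via C13-epimeric ketone 22 (not isolated)
Conditions: Cu(OAc)2 (5 mol%), 1,2-bis(diphenylphosphino)benzene (5 mol%), (EtO)2MeSiH, t-BuOH, toluene, rt; then NaOMe (cat.), MeOH/THF, rt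
Reagents that add atoms: none
Why: The phosphine-ligated monovalent copper hydride formed in situ should deliver hydride only to the β-carbon C12 (conjugate reduction), and methoxide then equilibrates the single enolisable centre C13 to the trans-fused ketone, in which the C24 branch is equatorial on ring C instead of 1,3-diaxial to the C8 methyl.

Step 14
Reactants: 23 pentacyclic furyl ketone
Product: 24 C24 tosylhydrazone
Conditions: TsNHNH2, EtOH, 70 °C
Reagents that add atoms: p-toluenesulfonyl hydrazide, Cc1ccc(cc1)S(=O)(=O)NN
Why: Condensation of the aryl ketone with the sulfonyl hydrazide should give the hydrazone without added acid, which spares the furan and the silyl ether; any exchange at C13 returns the trans epimer.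

Step 15
Reactants: 24 tosylhydrazone
Product: 26 pentacyclic fused furan C16 silyl ether, via N-boryl hydrazine 25 (not isolated)
Conditions: catecholborane, CHCl3, 0 °C to rt; NaOAc·3H2O, 60 °C
Reagents that add atoms: none
Why: Hydroboration of the C=N bond and acetate-induced loss of sulfinate should give a diazene that extrudes N2 to leave the C24 methylene (Kabalka variant of the Caglioti tosylhydrazone reduction), a path without a C24 cation that leaves C13 and the C16 silyl ether alone.

Step 16
Reactants: 26 furan silyl ether
Product: 27 pentacyclic furan C16 alcohol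
Conditions: Bu4NF, THF, rt
Reagents that add atoms: none
Why: Fluoride-induced desilylation should free the secondary C16 alcohol with retention, since the C–O bond is not broken.

Step 17
Reactants: 27 furan alcohol
Product: 28 pentacyclic furan C16 acetate
Conditions: Ac2O, pyridine, DMAP (cat.), CH2Cl2, rt
Reagents that add atoms: acetic anhydride, CC(=O)OC(C)=O
Why: DMAP-catalysed acylation of the secondary alcohol should install the acetate with retention at C16.

Step 18
Reactants: 28 furan acetate
Product: 30 C25-hydroxybutenolide (hemiketal epimers), via furan endoperoxide 29 (not isolated)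
Conditions: O2, visible light, tetraphenylporphyrin (cat.), i-Pr2NEt, CH2Cl2, −78 °C
Reagents that add atoms: dioxygen, O=O
Why: [4+2] Cycloaddition of singlet oxygen across the two furan α-carbons gives an endoperoxide in which only the unsubstituted α-carbon bears a hydrogen, so the amine-induced Kornblum–DeLaMare fragmentation can only place the lactone carbonyl there and the hydroxyl at C25.

Step 19
Reactants: 30 hydroxybutenolide
Product: 31 target CNP0193439.1
Conditions: p-TsOH·H2O (cat.), 4 Å MS, benzene, 50 °C
Reagents that add atoms: none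
Why: Acid-catalysed dehydration of the tertiary hemiketal can only proceed toward C24, the sole hydrogen-bearing neighbour of C25, and should give the conjugated γ-alkylidene butenolide whose alkene geometry is fixed by ring D.

**Compound list**

1 | (+)-sclareolide | O=C1C[C@H]2[C@](C)(O1)CC[C@H]1C(C)(C)CCC[C@]21C | starting material
2 | (1R,2R,4aS,8aS)-1-(2-hydroxyethyl)-2,5,5,8a-tetramethyldecahydronaphthalen-2-ol (8α,12-diol) | OCC[C@H]1[C@](C)(O)CC[C@H]2C(C)(C)CCC[C@]12C | intermediate
3 | 2-[(1R,2R,4aS,8aS)-2-hydroxy-2,5,5,8a-tetramethyldecahydronaphthalen-1-yl]ethyl acetate | CC(=O)OCC[C@H]1[C@](C)(O)CC[C@H]2C(C)(C)CCC[C@]12C | intermediate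
4 | C8 chlorosulfite of 3 | CC(=O)OCC[C@H]1[C@](C)(OS(=O)Cl)CC[C@H]2C(C)(C)CCC[C@]12C | intermediate (not isolated)
5 | 2-[(1S,4aS,8aS)-5,5,8a-trimethyl-2-methylenedecahydronaphthalen-1-yl]ethyl acetate | CC(=O)OCC[C@H]1C(=C)CC[C@H]2C(C)(C)CCC[C@]12C | intermediate
6 | γ-bicyclohomofarnesol, 2-[(1S,4aS,8aS)-5,5,8a-trimethyl-2-methylenedecahydronaphthalen-1-yl]ethanol | OCC[C@H]1C(=C)CC[C@H]2C(C)(C)CCC[C@]12C | intermediate
7 | γ-bicyclohomofarnesal, 2-[(1S,4aS,8aS)-5,5,8a-trimethyl-2-methylenedecahydronaphthalen-1-yl]acetaldehyde | O=CC[C@H]1C(=C)CC[C@H]2C(C)(C)CCC[C@]12C | intermediate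
8 | furan-3-carbaldehyde | O=Cc1ccoc1 | starting material
9 | allylboronic acid pinacol ester | C=CCB1OC(C)(C)C(C)(C)O1 | starting material
10 | pinacol borate ester of 11 | C=CC[C@@H](OB1OC(C)(C)C(C)(C)O1)c1ccoc1 | intermediate (not isolated)
11 | (R)-1-(furan-3-yl)but-3-en-1-ol | O[C@@H](c1ccoc1)CC=C | intermediate
12 | acrolein | C=CC=O | starting material
13 | C2-lithiated lithium alkoxide of 11 | [Li]O[C@@H](c1ccoc1[Li])CC=C | intermediate (not isolated)
14 | (1R)-1-[2-(1-hydroxyprop-2-en-1-yl)furan-3-yl]but-3-en-1-ol, both epimers at the allylic carbinol | O[C@@H](c1ccoc1C(O)C=C)CC=C | intermediate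
15 | 1-{3-[(1R)-1-hydroxybut-3-en-1-yl]furan-2-yl}prop-2-en-1-one | O[C@@H](c1ccoc1C(=O)C=C)CC=C | intermediate
16 | 1-{3-[(1R)-1-(tert-butyldimethylsilyloxy)but-3-en-1-yl]furan-2-yl}prop-2-en-1-one | CC(C)(C)[Si](C)(C)O[C@@H](c1ccoc1C(=O)C=C)CC=C | intermediate
17 | (4R)-4-(tert-butyldimethylsilyloxy)-4,5-dihydro-8H-cyclohepta[b]furan-8-one | CC(C)(C)[Si](C)(C)O[C@@H]1CC=CC(=O)c2occc21 | intermediate
18 | iron enolate of the Giese adduct (C8–C14 bond formed, C12 aldehyde free; drawn as the enolate anion) | CC(C)(C)[Si](C)(C)O[C@@H]1C[C@H](C=C([O-])c2occc21)[C@]1(C)CC[C@H]2C(C)(C)CCC[C@]2(C)[C@H]1CC=O | intermediate (not isolated)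
19 | pentacyclic aldol: C24 furyl ketone, C12-OH (equatorial epimer drawn, either serves), 8β-Me, 9α-H, 14α-H, 13β-H, (16R)-OTBS cis to H14 | CC(C)(C)[Si](C)(C)O[C@@H]1C[C@@H]2[C@@H](C(=O)c3occc31)[C@H](O)C[C@H]1[C@@]2(C)CC[C@H]2C(C)(C)CCC[C@]12C | intermediate
20 | C12 mesylate of 19 | CC(C)(C)[Si](C)(C)O[C@@H]1C[C@@H]2[C@@H](C(=O)c3occc31)[C@H](OS(C)(=O)=O)C[C@H]1[C@@]2(C)CC[C@H]2C(C)(C)CCC[C@]12C | intermediate (not isolated)
21 | pentacyclic C12=C13 enone conjugated to the C24 furyl ketone, (16R)-OTBS | CC(C)(C)[Si](C)(C)O[C@@H]1C[C@@H]2C(C(=O)c3occc31)=CC[C@H]1[C@@]2(C)CC[C@H]2C(C)(C)CCC[C@]12C | intermediate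
22 | C13-epimeric (cis C/D) C24 furyl ketone | CC(C)(C)[Si](C)(C)O[C@@H]1C[C@@H]2[C@H](C(=O)c3occc31)CC[C@H]1[C@@]2(C)CC[C@H]2C(C)(C)CCC[C@]12C | intermediate (not isolated)
23 | pentacyclic C24 furyl ketone, trans C/D (13β-H, 14α-H), (16R)-OTBS | CC(C)(C)[Si](C)(C)O[C@@H]1C[C@@H]2[C@@H](C(=O)c3occc31)CC[C@H]1[C@@]2(C)CC[C@H]2C(C)(C)CCC[C@]12C | intermediate
24 | C24 tosylhydrazone of 23 | CC(C)(C)[Si](C)(C)O[C@@H]1C[C@@H]2[C@@H](C(=NNS(=O)(=O)c4ccc(C)cc4)c3occc31)CC[C@H]1[C@@]2(C)CC[C@H]2C(C)(C)CCC[C@]12C | intermediate
25 | N-(catecholboryl)-N'-tosyl hydrazine at C24 | CC(C)(C)[Si](C)(C)O[C@@H]1C[C@@H]2[C@@H](C(N(B4Oc5ccccc5O4)NS(=O)(=O)c4ccc(C)cc4)c3occc31)CC[C@H]1[C@@]2(C)CC[C@H]2C(C)(C)CCC[C@]12C | intermediate (not isolated)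
26 | pentacyclic fused furan (C24 methylene), (16R)-OTBS | CC(C)(C)[Si](C)(C)O[C@@H]1C[C@@H]2[C@@H](Cc3occc31)CC[C@H]1[C@@]2(C)CC[C@H]2C(C)(C)CCC[C@]12C | intermediate
27 | pentacyclic fused furan, (16R)-alcohol | O[C@@H]1C[C@@H]2[C@@H](Cc3occc31)CC[C@H]1[C@@]2(C)CC[C@H]2C(C)(C)CCC[C@]12C | intermediate
28 | pentacyclic fused furan, (16R)-acetate | CC(=O)O[C@@H]1C[C@@H]2[C@@H](Cc3occc31)CC[C@H]1[C@@]2(C)CC[C@H]2C(C)(C)CCC[C@]12C | intermediate
29 | furan 2,5-endoperoxide of 28 | CC(=O)O[C@@H]1C[C@@H]2[C@@H](CC34OOC(O3)C=C41)CC[C@H]1[C@@]2(C)CC[C@H]2C(C)(C)CCC[C@]12C | intermediate (not isolated)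
30 | C25-hydroxybutenolide (hemiketal epimers), (16R)-acetate | CC(=O)O[C@@H]1C[C@@H]2[C@@H](CC3(O)OC(=O)C=C31)CC[C@H]1[C@@]2(C)CC[C@H]2C(C)(C)CCC[C@]12C | intermediate
31 | CNP0193439.1 | CC(=O)O[C@@H]1C[C@@H]2[C@@H](C=C3OC(=O)C=C31)CC[C@H]1[C@@]2(C)CC[C@H]2C(C)(C)CCC[C@]12C | target

**Step count**

Total: 19 steps. Longest linear sequence: 14 steps (steps 1–5 or steps 6–10, then steps 11–19).

**Steps most likely to fail**

1. Step 11. The cascade may stall after the intermolecular Giese addition, either because the enolate is protonated by the alcohol before the aldol closes or because the aldehyde is lost to acetal formation or hydrosilylation. Facial discrimination at C14 may also be incomplete. The fallback sets out from alcohol 6 and enone 17 and returns at enone 21, separating the two bond formations. The same Fe(acac)3/PhSiH3 conditions in EtOH/ethylene glycol are run as a plain reductive olefin coupling on the alcohol and should give the Giese keto alcohol F1, where any C14 epimer can be separated. Oxidation with n-Pr4N[RuO4]/NMO gives keto aldehyde F2. KOH in MeOH then effects an intramolecular aldol condensation of the C13 methylene onto the C12 aldehyde and delivers 21 directly.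

2. Step 7. The deprotonation may not be regioselective (C5 against C2 lithiation), and the dianion may oligomerise acrolein instead of adding to it. The fallback sets out from alcohol 11 and returns at silyloxy dienone 16, replacing directed deprotonation by halogen–metal exchange. Silylation (TBSCl, imidazole, DMF) gives silyl ether F3. Bromination with NBS in DMF at 0 °C at the furan α-position next to the side chain gives 2-bromofuran F4. Bromine–lithium exchange with n-BuLi in Et2O at −78 °C and immediate trapping with acrolein, fast enough to outrun 1,4-silyl migration, gives allylic alcohol F5. MnO2 oxidation of F5 gives 16, which also removes the need for the selective oxidation of step 8.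

3. Step 15. Hydride delivery to the hindered, furan-conjugated hydrazone may be sluggish, or the hydrazone may decompose by base-induced elimination to a C13–C24 alkene. The fallback sets out from ketone 23 and returns at furan 26, using radical deoxygenation of the carbinol. NaBH4 in MeOH/THF gives the C24 carbinol F6. PhOC(S)Cl with pyridine and DMAP gives the O-phenyl thionocarbonate F7. Bu3SnH with AIBN in toluene at 90 °C (Barton–McCombie) then removes the oxygen through the furan-stabilised C24 radical and gives 26.

**Further compounds**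

F1 | step 11 | Giese keto alcohol (C8–C14 bond formed, C13 methylene, C12 primary alcohol) | CC(C)(C)[Si](C)(C)O[C@@H]1C[C@H](CC(=O)c2occc21)[C@]1(C)CC[C@H]2C(C)(C)CCC[C@]2(C)[C@H]1CCO
F2 | step 11 | keto aldehyde (C12 aldehyde, C24 furyl ketone) | CC(C)(C)[Si](C)(C)O[C@@H]1C[C@H](CC(=O)c2occc21)[C@]1(C)CC[C@H]2C(C)(C)CCC[C@]2(C)[C@H]1CC=O
F3 | step 7 | (R)-tert-butyl{[1-(furan-3-yl)but-3-en-1-yl]oxy}dimethylsilane | CC(C)(C)[Si](C)(C)O[C@@H](c1ccoc1)CC=C
F4 | step 7 | (R)-{[1-(2-bromofuran-3-yl)but-3-en-1-yl]oxy}(tert-butyl)dimethylsilane | CC(C)(C)[Si](C)(C)O[C@@H](c1ccoc1Br)CC=C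
F5 | step 7 | 1-{3-[(1R)-1-(tert-butyldimethylsilyloxy)but-3-en-1-yl]furan-2-yl}prop-2-en-1-ol | CC(C)(C)[Si](C)(C)O[C@@H](c1ccoc1C(O)C=C)CC=C
F6 | step 15 | C24 carbinol of 23 (epimers at C24) | CC(C)(C)[Si](C)(C)O[C@@H]1C[C@@H]2[C@@H](C(O)c3occc31)CC[C@H]1[C@@]2(C)CC[C@H]2C(C)(C)CCC[C@]12C
F7 | step 15 | C24 O-phenyl thionocarbonate | CC(C)(C)[Si](C)(C)O[C@@H]1C[C@@H]2[C@@H](C(OC(=S)Oc4ccccc4)c3occc31)CC[C@H]1[C@@]2(C)CC[C@H]2C(C)(C)CCC[C@]12C
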